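You take your reading when 30% of the starting material is gone, and you compare flasks at that conversion, not at a clock time.

    starting material + free catalyst → catalyst intermediate A (k1 = 1900 L mol⁻¹ s⁻¹)
    reagent + catalyst intermediate A ⇌ catalyst intermediate B (K2 = 73 L mol⁻¹, k2 = 150 L mol⁻¹ s⁻¹)
    catalyst intermediate B → free catalyst + product (k3 = 9.9 s⁻¹)
    reagent ⇌ dormant form (K4 = 4.2, k4 = 0.074 s⁻¹)

starting material 10 mM; reagent 25.0 mM; free catalyst 0.25 mM

- apparent order in free catalyst when 30% of the starting material are converted (percent change of the rate of making product for one percent more free catalyst charged)
- apparent order in reagent when 30% of the starting material are converted (percent change of the rate of making product for one percent more reagent charged)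

Reagent leaves by two roads, so divide one rate by the other and time drops out. Suppose for now that the whole catalyst sits as catalyst intermediate A and that dormant form never returns. Reagent binds to A, but B falls back at 2.05 s⁻¹ and goes on at 9.9 s⁻¹, so some binding is wasted. Reagent concentration cancels as well, leaving 0.074 s⁻¹ × (9.9 s⁻¹ + 2.05 s⁻¹) / (150 L mol⁻¹ s⁻¹ × 9.9 s⁻¹ × 0.25 mM) = 2.38. This is the drain ratio: dormant form made per product made.

At the reading, 3.00 mM of starting material is used up. Product lags that by what the catalyst still holds, which can't exceed the 0.25 mM charged; I neglect this lag and count the whole amount as product, so a first guess leaves 14.9 mM of reagent.

But the catalyst isn't all A. At that reagent level, one turnover spends these waits: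

| Catalyst form | Wait per turnover |
|---|---|
| free catalyst | 0.0752 s |
| intermediate A | 0.542 s |
| intermediate B | 0.101 s |

A is the resting state, its wait being longer than the others, and it holds a share of 75.5%. Dividing the drain ratio by that share gives 9.47 mM of dormant form and leaves 12.5 mM of reagent.

The rate is the catalyst divided by the summed waits, so one percent more reagent at the reading raises it by about 0.755 of a percent. One percent more catalyst adds one percent directly and shrinks the dormant form, and one percent more reagent adds a hundredth of the charge.

The objection is that more reagent lowers A's share, which raises the drain. This enlarges the denominator from reagent left to 14.9 mM. I get 1.48 in catalyst and 1.27 in reagent.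

A last objection stands: dormant form returns at 18.0% of the loss rate at the reading, and I leave that uncorrected.

The forecast says 1.35 and 1.15, both below mine: “more catalyst gets there sooner with less reagent lost”.

The flask gives 1.5 in free catalyst and 1.2 in reagent, below my 1.27. In this flask at 5.23 s, reagent's forward half-life by loss to dormant form, 9.4 s, is shorter than by binding to A, 25 s, a ratio of 2.62, which is the drain ratio without its fall-back factor, 1.97, divided by a share of A of 75.2%. No reagent stands in the drain ratio, and the flask charged with twice the reagent reaches the same conversion in 0.602 of the time.

The rate constants come from no measurement; what happens was integrated by code.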